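If crystals of Ly stand in a flask, take dissolved Ry as held at its solubility. Ze, tied to it by Ry <-> Ze, is then held too. Take late Ze as under thermodynamic control: at this one temperature, one concentration for each charge of Jy that leaves Ly standing.

| flask | Jy | Dz | remark | time |
|---|---|---|---|---|
| zeta | 1.8 M | 1.2 M | run made earlier |  |
| flask | 1.2 M | 1.20 M |  | 10 h |

zeta run (percent of the Jy charged)

| time / min | Ry / % | Ze / % |
|---|---|---|
| 5.00 | 55 | 13 |
| 8.00 | 73 | 15 |
| 12.0 | 77 | 11 |
| 15.0 | 83 | 8 |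
| 25.0 | 93 | 6 |
| 40.0 | 92 | 7 |
| 60.0 | 89 | 5 |

(each reading ± 2 percentage points)

- what is said of Ry includes Ly
- Ly is a solid; its amount is given per volume of the solution
- candidate steps: Jy -> Ry; Ry <-> Ze; Jy <-> Xa; Xa -> Ze; Xa + Dz -> Xa.Dz; Ly <-> Ry

- ratio of Ry to Ze at 4.0 s
- ratio of Ry to Ze at 10 h

Read that concentration from the zeta run. The highest Ze reading is 15%. The later readings level within the scatter, so average the last three: 6.00% of the Jy charged. Multiply by the zeta charge of 1.8 M. This gives the Ze floor c_Z, the Ze concentration taken to stand over Ly, as read from the zeta run: 0.108 M. The scatter of 2 percentage points makes this mean the weak link.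

Carry c_Z to the flask. Divide by its 1.2 M of Jy, and Ze is 9.00% of the charge. Give the rest to Ry, and my estimate of the ratio at 10 h is 10.1. The time 4.0 s lies far before the first reading at 5.00 min, so this reckoning leaves the early ratio open.

The forecast says “If Ly is present, dissolved Ry is pinned”. It gives 10.5 at 10 h, range 7.5 to 17, against my 10.1, and 3.8 at 4.0 s, range 2.5 to 8.

    Jy → Ry (k = 0.00320 s⁻¹)
    Ry ⇌ Ze (K = 0.890, k = 0.00270 s⁻¹)
    Jy ⇌ Xa (K = 3.20, k = 0.00130 s⁻¹)
    Xa → Ze (k = 0.0170 s⁻¹)
    Xa + Dz → Xa.Dz (k = 0.00330 L mol⁻¹ s⁻¹)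
    Ly ⇌ Ry, rate k6*(cs6 - [Ry]) while solid is left; crystals form when [Ry] > cs6 (solubility = 0.0970 M, k = 0.150 s⁻¹)

The flask gives 52.9 at 4.0 s and 12.2 at 10 h. At 10 h the forward half-life of dissolved Ry into Ze is 0.071 h, far shorter than the run. Ze stands at 7.20% after 1.00 h and 7.19% after 100 h, with Ly at 79.5%. At 10.0 h that Ze is 0.0863 M in the flask. In the neighbour flask with 2.0 M of Jy, c_Z gives 5.40%. At 10.0 h that flask stores Ly at 85.6% and Ze at 4.32%, which is 0.0864 M of Ze.

The readings are simulated for an exercise; noise was put on by code.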